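The earlier runs and the new flask stem from a simulated flask with made-up constants.

**One step.** I began from a one-step world, in which each partner turns one substrate into product. There theta's c(partner) of 0.028 M covers its 0.0140 M of substrates. Yet theta's reacted part read 9.00% at 3.00 h, its last reading.

all flasks: precatalyst 0.35 mM

|  | left-handed substrate | right-handed substrate | partner | remark | time |
|---|---|---|---|---|---|
| theta | 0.0070 M | 0.0070 M | 0.028 M | run made earlier |  |
| gamma | 0.028 M | 0.028 M | 0.028 M | run made earlier |  |
| flask | 0.014 M | 0.014 M | 0.0280 M |  | 3.0 h |

| run | time / h | left-handed substrate / % | right-handed substrate / % |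
|---|---|---|---|
| theta | 0.833 | 42.7 | 48.1 |
| theta | 1.50 | 42.0 | 48.6 |
| theta | 2.50 | 39.9 | 50.6 |
| theta | 3.00 | 39.8 | 51.2 |
| gamma | 0.250 | 49.2 | 51.2 |
| gamma | 0.500 | 49.4 | 48.6 |
| gamma | 1.33 | 47.5 | 50.6 |
| gamma | 3.00 | 45.9 | 48.5 |

(standard deviation of a reading: 1 percentage point)

- free catalyst is single-handed; left-handed substrate and right-handed substrate are mirror images of each other, charged as a racemate, each of them at the stated concentration
- the numbers in the tables scatter by 1 percentage point (one standard deviation)
- an excess is the difference of the two amounts in percent of their sum
- an excess is below zero if the other one leads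

* part of the left-handed substrate and right-handed substrate charged together that has reacted at 3.0 h
* excess of left-handed product over right-handed product in the product at 3.0 h
* excess of right-handed substrate over left-handed substrate among what is left of the two at 3.0 h

**The decision.** I kept partner, precatalyst and time for the next run and chose c(left-handed substrate) = 0.014 M. That is a factor 2.00 above theta and 2.00 below gamma, midway on a logarithmic scale, so a straight line between the runs needs no mechanism.

**Partner share.** I carried the partner share φ, the substrate reacted per partner charged. At 3.00 h theta gave 4.50% and gamma 11.2%. Their logarithms, −1.35 and −0.951, average −1.15, which gave a reckoned partner share of 7.10% for the flask. In the flask the reacted part is then 7.10%.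

**Handedness.** Single readings of theta scatter too widely for a ratio, so I assumed a steady eP and pooled its four readings, which stand at different stages of the run. Their summed excess of right-handed over left-handed substrate, divided by their summed reacted part, gave a reading of 91.9% for eP. Carried to the flask, that gave eS of 7.02%. I charged the flask unchanged.

**The check.** The forecast gave 9%, 50% and 9%, on the ground that “The flask lies between these”, and its eP differed from mine. The flask gave a reacted part of 6.37%, eP of 91.4% and eS of 6.23%.

    partner + catalyst intermediate B → free catalyst + right-handed product (k = 0.710 M⁻¹ s⁻¹)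
    free catalyst + left-handed substrate ⇌ catalyst intermediate A (K = 2000 M⁻¹, k = 4.00 M⁻¹ s⁻¹)
    partner + catalyst intermediate A → free catalyst + left-handed product (k = 1.80 M⁻¹ s⁻¹)
    partner + precatalyst → free catalyst + spent reagent (k = 0.00560 M⁻¹ s⁻¹)
    2 partner → self-condensation product (k = 0.0150 M⁻¹ s⁻¹)
    free catalyst + right-handed substrate ⇌ catalyst intermediate B (K = 32.0 M⁻¹, k = 13.0 M⁻¹ s⁻¹)
    partner → decomposed reagent (k = 3.50 × 10⁻⁴ s⁻¹)

**Partner's fate.** The flask's share φ was 6.37% against my 7.10%; at 0.300 h the route through catalyst intermediate A was taking partner at 3.95 × 10⁻⁵ s⁻¹, decomposition and self-condensation were removing it at 6.71 × 10⁻⁴ s⁻¹, far faster than that, and this limiting reagent ended at 0.28% of its charge. The neighbour flask, charged with 0.0014 M of precatalyst, reached a share of 17.7%, 2.49 times my reckoned figure, with 0.027% of its partner left.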